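Numbering used throughout: C1 and C5 are the bridgeheads (C1 next to the CMe2 carbon C8), C9 is the bridging ketone, ring A is C1–C2–C3–C4–C5–C9 and ring B is C1–C8–C7–C6–C5–C9. The same atom labels are kept for the monocyclic precursors.

## The problem

Target 38 is a bicyclo[3.3.1]nonane-2,4,9-trione. Ring A carries the enolised 3-(3-hydroxybenzoyl) triketone, ring B carries the gem-dimethyl carbon C8 and the geranyl-bearing C7, and both bridgeheads are quaternary and prenylated. The most congested bond is C1–C8, which joins two fully substituted carbons and should be in place before C1 becomes quaternary. There are three stereocentres (1S,5S,7S). The bicycle ties C1 to C5, so only the absolute sense of the bridgehead pair and the configuration of C7 relative to it are independent. In a monocyclic precursor the bridgehead pair appears as a 1,3-cis relation across C9, which the bulky C8 group on C1 can impose during alkylation at C5. C7 (geranyl endo, on the ring A side) can be left to the bicycle, because C3 blocks the endo face. The configuration of C1 itself comes from telling apart the C2 and C9 carbonyls, which are equivalent in any simple malonate-derived ring, so it needs an external chiral agent. Four trisubstituted alkenes rule out strong acid, electrophilic halogen and hydrogenation; the free triketone enol cyclises onto prenyl groups under acid; the non-enolisable C2/C9 and C4/C9 diketones are open to retro-Claisen cleavage by hot hydroxide. The key step rests on C6 and C7: C6 is a CH2 on quaternary C5 and C7 lies between C6 and quaternary C8. C6 can therefore be the end of an acetic acid arm and C7 a bromoalkene carbon with an exocyclic CH2. Neither neighbour of the new bond bears hydrogen, and the methylidene left at C7 is the handle for the geranyl chain.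

## Retrosynthesis

**38 ⇒ 37.** No skeletal bond is cut. The C2 methyl enol ether and the aryl silyl ether of 37 are removed together by hydroxide. The methyl vinylogous ester keeps the triketone non-acidic and unable to cyclise onto the prenyl groups during all organometallic steps.

**37 ⇒ 31 + 35.** The C3–aroyl bond is cut. In 31 the vinylic C3–H is the only acidic C–H, since both bridgeheads are quaternary, so a hindered lithium amide followed by aroyl chloride 35 should do. Carrying the aroyl group from the monocycle would expose an aryl ketone to the cathode and to 9-BBN. Chloride 35 comes from 3-hydroxybenzoic acid 32 through silyl ether 34.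

**31 ⇒ 24 + 29.** The sp3–sp2 bond between the first and second carbon of the geranyl chain is cut. Hydroboration of the methylidene of 24 and coupling with alkenyl iodide 29 set C7 and finish the chain. Bringing the whole geranyl group in earlier would put C7 into a monocycle with no controlling element and add two alkenes to the radical step. Iodide 29 comes from enyne 27 by carboalumination, and 27 from bromide 25 and acetylide 26.

**24 ⇒ 23 (key step).** The C6–C7 bond is cut. The neighbouring cuts are worse: C5–C6 would need a neopentyl electrophile, C1–C8 would close a ring by joining two quaternary carbons, and C7–C8 would give up the quaternary carbon already bought in step 1. Precursor 23 is monocyclic and holds every core carbon. The forward reaction must join a primary radical at C6 to an alkenylnickel at C7 faster than the radical rearranges.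

**23 ⇒ 21 ⇒ 19.** Functional-group changes only: N-acyloxyphthalimide from acid 21, acid from tert-butyl ester 19. The tert-butyl ester is chosen because it can be cleaved without hydroxide (retro-Claisen risk) and without strong protic acid (prenyl groups).

**19 ⇒ 18 ⇒ 17.** The two C5–carbon bonds are cut; C5 is the carbon of the C4/C9 β-dicarbonyl. The order matters: acetate arm first (from 16), prenyl second (from 6), so that the prenyl group enters anti to the C8 group on C1 and the arm ends cis to it. C-alkylation must win over O-alkylation.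

**17 ⇐ 15 ⇐ 14 ⇐ 13.** This is where absolute configuration enters. O-Methylation of the achiral trione 13 makes C1 stereogenic. An enantioselective alkylation at C5 cannot set C1, because C1 is already fixed in 14, and no precedented reagent distinguishes the two enantiotopic enol oxygens of 13. Racemic 14, a vinylogous acid, is therefore resolved as cinchona alkaloid salt 15. The unwanted enantiomer returns to achiral 13 on hydrolysis, so the loss is not final.

**13 ⇒ 11 ⇒ 8 + 9.** The C2–C3 and C9–C5 bonds are cut (numbering of 13; the two sides are equivalent). Dichloride 10 of acid 8 acylates both methylene groups of acetonedicarboxylate 9. The ester groups make C3 and C5 soft, chelating nucleophiles and are then lost as CO2. Acetone itself would need two Claisen condensations at the most hindered carbonyls with a hard enolate.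

**8 ⇒ 7 ⇒ 5 ⇒ 3 ⇒ 1 + 2.** Saponification, malonate prenylation, bromoboration of the alkyne, and conjugate addition of acetylide 2 to alkylidene malonate 1. In 1 the C1–C8 bond already exists as the alkene, so the vicinal quaternary pair is never made by joining two hindered carbons.

## Roads not taken

**Alternative 1:** The cut is C4–C5, closing ring A last. Ph3PAuNTf2 (monovalent gold) would activate the ethoxy ynone of silyl enol ether A2, and C5 of the enol ether would attack C4 in a 6-endo-dig closure to give vinylogous ester A1. This road is more convergent than the chosen one: A1 already carries the geranyl chain and needs only C3 aroylation and deprotection, two steps against four. Its weak points lie before the key step. A2 needs C1 quaternary between C8 and an ynone acyl group, a regiodefined tetrasubstituted C5=C9 enol ether, and C7 set relative to C1 on a monocyclic cyclohexanone with no strong controlling element. In the gold step the C1 prenyl alkene is placed 1,6 to the activated alkyne and can compete as a nucleophile, and 5-exo attack at C3 is a second leak. The chosen plan pays with two extra late steps but obtains C1–C8 from a commercial malonate and C7 from the facial bias of the bicycle.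

**Alternative 2:** The cut is C7–C8. Fe(acac)3 and PhSiH3 would deliver a hydrogen atom to the isopropenyl CH2 of diketone A4, and the tertiary C8 radical would add 6-exo-dig to the propargyl alkyne to give A3. In precedent this road is better than the chosen one: hydrogen-atom-transfer radical cyclisations are documented, no electrochemistry is needed, and C5 of A4 is epimerisable, so only the cis isomer need cyclise. Its cost is that prenyl groups cannot be present, since trisubstituted alkenes also accept the hydrogen atom. A3 therefore carries allyl on C1 and hydrogen on C5. After the key step it needs bridgehead prenylation at C5 and cross-metathesis of the allyl group beside the new methylidene, on top of the same four closing steps. The quaternary, isopropenyl-bearing C1 of A4 is no easier to make than the malonate-derived C1 used here, and the absolute configuration of C1 poses the same problem. Against the better precedent the chosen plan sets a precursor that already holds both prenyl groups and a shorter endgame.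

**Alternative 3:** The cuts are C1–C2 and C7–C8, made together. Irradiation of dioxinone A6 at 300 nm would join its C2=C7 alkene to the tethered C1=C8 enone alkene, and K2CO3 in methanol would then open the C2–C7 cyclobutane bond by retro-aldol to give keto ester A5. This is the only road that creates both quaternary carbons C1 and C8 in one step from flat carbons, and the retro-aldol unzip is reliable chemistry. Against this the chosen plan can only say that it obtains the same C1–C8 pair in step 1 from a commercial alkene. The weak points are the [2+2] addition to a tetrasubstituted alkene, prenyl groups that can also react at 300 nm, and the oxidation level of A5. A5 has no C4 carbonyl, so an oxidation next to quaternary C5 is needed, and its C7 ester must be reduced and extended to the geranyl chain. At least seven steps would follow the key step.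

Key step: step 13

## Route

Assumption: the target is written as its C2-keto/C4-enol tautomer; the enol tautomers interconvert and are one compound.
Assumption: of the pseudo-enantiomeric bases quinidine and quinine, step 8 uses the one whose less soluble salt is that of the (6R)-enantiomer of 14.
Remark: CIP descriptors change between 31, 37 and 38 only because substituent priorities change; the spatial arrangement is the same.

Step 1
Reactants: 1 diethyl 2-(propan-2-ylidene)propanedioate; 2 ethynylmagnesium bromide
Product: 3 diethyl 2-(2-methylbut-3-yn-2-yl)propanedioate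
Conditions: THF, 0 °C to rt; 1 M HCl
Reagents that add atoms: none
Why: Conjugate addition of an alkynyl Grignard reagent to a doubly activated alkylidene malonate; the C1–C8 bond is already present as the alkene, so quaternary C8 forms by attack of a slim sp nucleophile.

Step 2
Reactants: 3 diethyl 2-(2-methylbut-3-yn-2-yl)propanedioate
Product: 5 diethyl 2-(3-bromo-2-methylbut-3-en-2-yl)propanedioate, via diethyl 2-[(3Z)-4-(9-borabicyclo[3.3.1]nonan-9-yl)-3-bromo-2-methylbut-3-en-2-yl]propanedioate 4 (not isolated)
Conditions: B-bromo-9-BBN, CH2Cl2, 0 °C; AcOH, 0 °C to rt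
Reagents that add atoms: B-bromo-9-borabicyclo[3.3.1]nonane, BrB1C2CCCC1CCC2
Why: syn-Bromoboration of the terminal alkyne puts boron on the terminal carbon and bromine on C7, and protodeboronation with acetic acid leaves the 2-bromo-1-alkene; esters are inert and no trisubstituted alkene is present yet.

Step 3
Reactants: 5 diethyl 2-(3-bromo-2-methylbut-3-en-2-yl)propanedioate; 6 1-bromo-3-methylbut-2-ene (prenyl bromide)
Product: 7 diethyl 2-(3-bromo-2-methylbut-3-en-2-yl)-2-(3-methylbut-2-en-1-yl)propanedioate
Conditions: NaH, DMF, 0 to 40 °C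
Reagents that add atoms: none
Why: Malonate alkylation with an allylic bromide; the tertiary substituent slows but should not prevent C-alkylation of the planar ester enolate, and O-alkylation is not competitive for a malonate.

Step 4
Reactants: 7 diethyl 2-(3-bromo-2-methylbut-3-en-2-yl)-2-(3-methylbut-2-en-1-yl)propanedioate
Product: 8 2-(3-bromo-2-methylbut-3-en-2-yl)-2-(3-methylbut-2-en-1-yl)propanedioic acid
Conditions: KOH (excess), EtOH–H2O 3:1, 90 °C; 2 M HCl, 0 °C
Reagents that add atoms: potassium hydroxide, [K+].[OH-]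
Why: Saponification; the hindered diester needs forcing aqueous-alcoholic hydroxide, which an unactivated 2-bromoalkene should tolerate, and the dialkylmalonic acid does not decarboxylate at this temperature.

Step 5
Reactants: 8 2-(3-bromo-2-methylbut-3-en-2-yl)-2-(3-methylbut-2-en-1-yl)propanedioic acid; 9 dimethyl 3-oxopentanedioate
Product: 11 dimethyl 5-(3-bromo-2-methylbut-3-en-2-yl)-5-(3-methylbut-2-en-1-yl)-2,4,6-trioxocyclohexane-1,3-dicarboxylate (enolised), via 2-(3-bromo-2-methylbut-3-en-2-yl)-2-(3-methylbut-2-en-1-yl)propanedioyl dichloride 10 (not isolated)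
Conditions: (COCl)2, DMF (cat.), CH2Cl2, 0 °C to rt, evaporate; 9, MgCl2, Et3N, MeCN, 0 °C to rt
Reagents that add atoms: none
Why: Acid chloride formation, then double C-acylation of the magnesium-chelated enolate of 9 (Claisen-type [3+3] annulation, the classical assembly of gem-dialkyl cyclohexanetriones from dialkylmalonyl chlorides); the second acylation is intramolecular and six-membered, and magnesium chelation directs it to carbon.

Step 6
Reactants: 11 dimethyl 5-(3-bromo-2-methylbut-3-en-2-yl)-5-(3-methylbut-2-en-1-yl)-2,4,6-trioxocyclohexane-1,3-dicarboxylate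
Product: 13 2-(3-bromo-2-methylbut-3-en-2-yl)-2-(3-methylbut-2-en-1-yl)cyclohexane-1,3,5-trione (achiral, enolised), via 5-(3-bromo-2-methylbut-3-en-2-yl)-5-(3-methylbut-2-en-1-yl)-2,4,6-trioxocyclohexane-1,3-dicarboxylic acid 12 (not isolated)
Conditions: 2 M NaOH, MeOH–H2O, 65 °C; 2 M HCl to pH 1, 40 °C
Reagents that add atoms: none
Why: Saponification and decarboxylation of the two β-keto ester units; in alkali the trione is a delocalised polyanion, which protects the non-enolisable C2/C9 diketone from retro-Claisen cleavage.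

Step 7
Reactants: 13 2-(3-bromo-2-methylbut-3-en-2-yl)-2-(3-methylbut-2-en-1-yl)cyclohexane-1,3,5-trione
Product: 14 rac-6-(3-bromo-2-methylbut-3-en-2-yl)-5-methoxy-6-(3-methylbut-2-en-1-yl)cyclohex-4-ene-1,3-dione (enolised vinylogous acid)
Conditions: Me3SiCHN2 (1.05 equiv), toluene–MeOH 4:1, 0 °C
Reagents that add atoms: (trimethylsilyl)diazomethane, C[Si](C)(C)C=[N+]=[N-]
Why: O-Methylation of a vinylogous acid with a diazoalkane; 13 should exist as the 3,5-dihydroxy-2,5-dienone whose two equivalent enol hydroxyls flank C1, so capping one gives racemic 14, and the regioisomer methylated at the central oxygen or any bis-ether is returned to 13 by dilute aqueous acid.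

Step 8
Reactants: 14 rac-6-(3-bromo-2-methylbut-3-en-2-yl)-5-methoxy-6-(3-methylbut-2-en-1-yl)cyclohex-4-ene-1,3-dione
Product: 15 cinchona alkaloid salt of the (6R)-enantiomer of 14 (enolate of the C4/C9 β-diketone)
Conditions: quinidine or quinine (0.55 equiv, chosen by trial to deposit the (6R) salt), acetone–EtOAc, fractional crystallisation
Reagents that add atoms: quinidine or quinine, COC1=CC2=C(C=CN=C2C=C1)C(C3CC4CCN3CC4C=C)O
Why: Classical resolution by crystallisation of diastereomeric salts; 14 is a vinylogous acid (pKa about 5), the alkaloid is a tertiary amine that cannot condense with the diketone, and the mother-liquor enantiomer is hydrolysed back to achiral 13 and recycled.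

Step 9
Reactants: 15 cinchona alkaloid salt of the (6R)-enantiomer of 14; 16 tert-butyl bromoacetate
Product: 18 tert-butyl 2-[(3R)-3-(3-bromo-2-methylbut-3-en-2-yl)-4-methoxy-3-(3-methylbut-2-en-1-yl)-2,6-dioxocyclohex-4-en-1-yl]acetate (ring C1 enolisable, not defined), via (6R)-6-(3-bromo-2-methylbut-3-en-2-yl)-5-methoxy-6-(3-methylbut-2-en-1-yl)cyclohex-4-ene-1,3-dione 17 (not isolated)
Conditions: EtOAc / 1 M HCl wash, evaporate; 16 (1.0 equiv), K2CO3, acetone, rt
Reagents that add atoms: none
Why: The salt is broken with acid and the β-dicarbonyl carbon C5 is C-alkylated by a soft α-halo ester (SN2); one equivalent of electrophile limits dialkylation, and C5 stays enolisable, so its configuration does not matter here.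

Step 10
Reactants: 18 tert-butyl 2-[(3R)-3-(3-bromo-2-methylbut-3-en-2-yl)-4-methoxy-3-(3-methylbut-2-en-1-yl)-2,6-dioxocyclohex-4-en-1-yl]acetate; 6 1-bromo-3-methylbut-2-ene
Product: 19 tert-butyl 2-[(1S,3R)-3-(3-bromo-2-methylbut-3-en-2-yl)-4-methoxy-1,3-bis(3-methylbut-2-en-1-yl)-2,6-dioxocyclohex-4-en-1-yl]acetate (acetate arm cis to the bromoalkenyl group)
Conditions: 6 (3 equiv), KOH (1.2 equiv), H2O–dioxane 1:1, 0 °C to rt
Reagents that add atoms: none
Why: Second C-alkylation of the β-dicarbonyl enolate in a protic medium that disfavours O-alkylation; on the nearly planar ring the bromide should approach C5 anti to the tertiary alkyl group on C1 (1,3-induction across C9), which sets C5 with the arm cis to the C8 chain.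

Step 11
Reactants: 19 tert-butyl 2-[(1S,3R)-3-(3-bromo-2-methylbut-3-en-2-yl)-4-methoxy-1,3-bis(3-methylbut-2-en-1-yl)-2,6-dioxocyclohex-4-en-1-yl]acetate
Product: 21 2-[(1S,3R)-3-(3-bromo-2-methylbut-3-en-2-yl)-4-methoxy-1,3-bis(3-methylbut-2-en-1-yl)-2,6-dioxocyclohex-4-en-1-yl]acetic acid, via the trimethylsilyl ester of acid 21 20 (not isolated)
Conditions: Me3SiOTf, 2,6-lutidine, CH2Cl2, 0 °C; pH 4 buffer
Reagents that add atoms: none
Why: Silyl triflate-mediated tert-butyl ester cleavage (loss of isobutene, then hydrolysis of the silyl ester on work-up); 19 has no enolisable position, and neither hydroxide nor strong protic acid touches the diketone, the enol ether or the prenyl groups.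

Step 12
Reactants: 21 2-[(1S,3R)-3-(3-bromo-2-methylbut-3-en-2-yl)-4-methoxy-1,3-bis(3-methylbut-2-en-1-yl)-2,6-dioxocyclohex-4-en-1-yl]acetic acid; 22 N-hydroxyphthalimide
Product: 23 1,3-dioxoisoindolin-2-yl 2-[(1S,3R)-3-(3-bromo-2-methylbut-3-en-2-yl)-4-methoxy-1,3-bis(3-methylbut-2-en-1-yl)-2,6-dioxocyclohex-4-en-1-yl]acetate
Conditions: N,N'-diisopropylcarbodiimide, DMAP (cat.), CH2Cl2, rt
Reagents that add atoms: none
Why: Carbodiimide (Steglich-type) esterification gives the redox-active N-acyloxyphthalimide under neutral conditions.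

Step 13
Reactants: 23 1,3-dioxoisoindolin-2-yl 2-[(1S,3R)-3-(3-bromo-2-methylbut-3-en-2-yl)-4-methoxy-1,3-bis(3-methylbut-2-en-1-yl)-2,6-dioxocyclohex-4-en-1-yl]acetate
Product: 24 (1R,5S)-2-methoxy-8,8-dimethyl-7-methylidene-1,5-bis(3-methylbut-2-en-1-yl)bicyclo[3.3.1]non-2-ene-4,9-dione
Conditions: NiBr2(dme) (20 mol %), 2,2'-bipyridine (24 mol %), LiBr, DMF, 0.01 M, undivided cell, zinc anode / carbon-foam cathode, constant current (about 3 F/mol), rt
Reagents that add atoms: none
Why: Proposed new method: cathodic reduction gives low-valent (bipyridine)nickel, and zerovalent nickel inserts into the C7–Br bond to give an alkenyl complex of divalent nickel, while electron transfer to the N-acyloxyphthalimide releases phthalimide anion, CO2 and the primary C6 radical. Capture of this radical by the tethered alkenylnickel gives trivalent nickel, and reductive elimination forms C6–C7; the zinc anode supplies the two electrons. The closest known reaction type is the intermolecular nickel-electrocatalytic decarboxylative alkenylation of redox-active esters with alkenyl halides, here run within one molecule. Ring B (six-membered) closes by reductive elimination from a seven-membered nickelacycle, the equivalent of a 6-exo closure at C7 that keeps the CH2 exocyclic. No stereocentre is formed; C1 and C5 come from 23, and only their cis arrangement of the C6 and C8 arms can bridge. The step needs nickel capture to outrun Dowd–Beckwith 3-exo attack of the C6 radical on the C4 and C9 carbonyls, hydrogen abstraction and dimerisation. The substrate helps: C4 is a deactivated vinylogous-ester carbonyl, C9 lies between two quaternary carbons, C5 and C8 carry no hydrogen for β-hydride loss, and the arm is trans to the C1 prenyl group, so 6-exo addition to that alkene is geometrically disfavoured. High dilution and a high nickel loading keep the radical short-lived and the coupling intramolecular.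

Step 14
Reactants: 25 5-bromo-2-methylpent-2-ene; 26 lithium acetylide–ethylenediamine complex
Product: 27 6-methylhept-5-en-1-yne
Conditions: DMSO, 0 °C to rt
Reagents that add atoms: none
Why: SN2 alkynylation of a primary homoallylic bromide by lithium acetylide in DMSO.

Step 15
Reactants: 27 6-methylhept-5-en-1-yne
Product: 29 (1E)-1-iodo-2,6-dimethylhepta-1,5-diene, via [(1E)-2,6-dimethylhepta-1,5-dien-1-yl]dimethylalane 28 (not isolated)
Conditions: AlMe3, Cp2ZrCl2 (25 mol %), CH2Cl2, 0 °C to rt; I2, THF, −30 to 0 °C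
Reagents that add atoms: trimethylaluminium, C[Al](C)C; iodine, II
Why: Zirconium-catalysed syn-carboalumination (Negishi) adds methyl and aluminium across the alkyne with aluminium at the terminus, and iodinolysis with retention gives the (E)-alkenyl iodide.

Step 16
Reactants: 24 (1R,5S)-2-methoxy-8,8-dimethyl-7-methylidene-1,5-bis(3-methylbut-2-en-1-yl)bicyclo[3.3.1]non-2-ene-4,9-dione; 29 (1E)-1-iodo-2,6-dimethylhepta-1,5-diene
Product: 31 (1R,5S,7S)-7-[(2E)-3,7-dimethylocta-2,6-dien-1-yl]-2-methoxy-8,8-dimethyl-1,5-bis(3-methylbut-2-en-1-yl)bicyclo[3.3.1]non-2-ene-4,9-dione (geranyl endo), via the (1R,5S,7S)-7-[(9-borabicyclo[3.3.1]nonan-9-yl)methyl] adduct of 24 30 (not isolated)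
Conditions: 9-BBN, THF, 0 °C to rt; 29, Pd(dppf)Cl2 (5 mol %), AsPh3, 3 M aq. K3PO4, DMF, rt
Reagents that add atoms: none
Why: 9-BBN hydroborates a 1,1-disubstituted alkene more than a hundred times faster than the trisubstituted prenyl alkenes and should leave the hindered C9 and vinylogous C4 carbonyls alone; hydrogen reaches C7 from the exo face because C3 of ring A lies over the endo face, so the borylmethyl group becomes endo (7S). B-alkyl Suzuki–Miyaura coupling then joins the primary alkylborane to 29 with retention of the E geometry.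

Step 17
Reactants: 32 3-hydroxybenzoic acid
Product: 34 3-[(tert-butyldimethylsilyl)oxy]benzoic acid, via tert-butyldimethylsilyl 3-[(tert-butyldimethylsilyl)oxy]benzoate 33 (not isolated)
Conditions: tBuMe2SiCl (2.4 equiv), imidazole, DMF, rt; AcOH–THF–H2O 3:1:1, rt
Reagents that add atoms: tert-butyldimethylsilyl chloride, CC(C)(C)[Si](C)(C)Cl
Why: Silylation of both acidic groups, then selective hydrolysis of the labile silyl ester with aqueous acetic acid, which spares the aryl silyl ether.

Step 18
Reactants: 34 3-[(tert-butyldimethylsilyl)oxy]benzoic acid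
Product: 35 3-[(tert-butyldimethylsilyl)oxy]benzoyl chloride
Conditions: (COCl)2, DMF (cat.), CH2Cl2, 0 °C to rt; used crude
Reagents that add atoms: oxalyl chloride, ClC(=O)C(Cl)=O
Why: Acid chloride formation under Vilsmeier catalysis; the aryl silyl ether is stable to the hydrogen chloride formed.

Step 19
Reactants: 31 (1R,5S,7S)-7-[(2E)-3,7-dimethylocta-2,6-dien-1-yl]-2-methoxy-8,8-dimethyl-1,5-bis(3-methylbut-2-en-1-yl)bicyclo[3.3.1]non-2-ene-4,9-dione; 35 3-[(tert-butyldimethylsilyl)oxy]benzoyl chloride
Product: 37 (1R,5R,7S)-3-{3-[(tert-butyldimethylsilyl)oxy]benzoyl}-7-[(2E)-3,7-dimethylocta-2,6-dien-1-yl]-2-methoxy-8,8-dimethyl-1,5-bis(3-methylbut-2-en-1-yl)bicyclo[3.3.1]non-2-ene-4,9-dione, via the 3-lithio derivative of 31 36 (not isolated)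
Conditions: LiTMP, THF, −78 °C; 35, −78 to −40 °C
Reagents that add atoms: none
Why: Lithiation of the vinylogous-ester α-carbon C3, the only acidic C–H once both bridgeheads are quaternary, followed by acylation with the aroyl chloride; this sequence is established for O-methylated bicyclic triketones of this family.

Step 20
Reactants: 37 (1R,5R,7S)-3-{3-[(tert-butyldimethylsilyl)oxy]benzoyl}-7-[(2E)-3,7-dimethylocta-2,6-dien-1-yl]-2-methoxy-8,8-dimethyl-1,5-bis(3-methylbut-2-en-1-yl)bicyclo[3.3.1]non-2-ene-4,9-dione
Product: 38 (1S,5S,7S)-7-[(2E)-3,7-dimethylocta-2,6-dien-1-yl]-4-hydroxy-3-(3-hydroxybenzoyl)-8,8-dimethyl-1,5-bis(3-methylbut-2-en-1-yl)bicyclo[3.3.1]non-3-ene-2,9-dione (CNP0290731.1)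
Conditions: LiOH·H2O, dioxane–H2O 4:1, 90 °C; 1 M HCl (work-up)
Reagents that add atoms: lithium hydroxide, [Li+].[OH-]
Why: Hydroxide adds to C2 of the doubly activated vinylogous ester and expels methoxide (addition–elimination), and the same reagent cleaves the aryl silyl ether. The product sits as its stable enolate until work-up, so neither retro-Claisen opening nor acid-induced cyclisation onto the prenyl groups should intervene.

## Compound list

1 | diethyl 2-(propan-2-ylidene)propanedioate | CCOC(=O)C(=C(C)C)C(=O)OCC | starting material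
2 | ethynylmagnesium bromide | C#C[Mg]Br | starting material
3 | diethyl 2-(2-methylbut-3-yn-2-yl)propanedioate | CCOC(=O)C(C(=O)OCC)C(C)(C)C#C | intermediate
4 | diethyl 2-[(3Z)-4-(9-borabicyclo[3.3.1]nonan-9-yl)-3-bromo-2-methylbut-3-en-2-yl]propanedioate | CCOC(=O)C(C(=O)OCC)C(C)(C)/C(Br)=C/B1C2CCCC1CCC2 | intermediate
5 | diethyl 2-(3-bromo-2-methylbut-3-en-2-yl)propanedioate | CCOC(=O)C(C(=O)OCC)C(C)(C)C(Br)=C | intermediate
6 | 1-bromo-3-methylbut-2-ene (prenyl bromide) | CC(C)=CCBr | starting material
7 | diethyl 2-(3-bromo-2-methylbut-3-en-2-yl)-2-(3-methylbut-2-en-1-yl)propanedioate | CCOC(=O)C(CC=C(C)C)(C(=O)OCC)C(C)(C)C(Br)=C | intermediate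
8 | 2-(3-bromo-2-methylbut-3-en-2-yl)-2-(3-methylbut-2-en-1-yl)propanedioic acid | OC(=O)C(CC=C(C)C)(C(=O)O)C(C)(C)C(Br)=C | intermediate
9 | dimethyl 3-oxopentanedioate | COC(=O)CC(=O)CC(=O)OC | starting material
10 | 2-(3-bromo-2-methylbut-3-en-2-yl)-2-(3-methylbut-2-en-1-yl)propanedioyl dichloride | ClC(=O)C(CC=C(C)C)(C(Cl)=O)C(C)(C)C(Br)=C | intermediate
11 | dimethyl 5-(3-bromo-2-methylbut-3-en-2-yl)-5-(3-methylbut-2-en-1-yl)-2,4,6-trioxocyclohexane-1,3-dicarboxylate | COC(=O)C1C(=O)C(C(=O)OC)C(=O)C(CC=C(C)C)(C(C)(C)C(Br)=C)C1=O | intermediate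
12 | 5-(3-bromo-2-methylbut-3-en-2-yl)-5-(3-methylbut-2-en-1-yl)-2,4,6-trioxocyclohexane-1,3-dicarboxylic acid | OC(=O)C1C(=O)C(C(=O)O)C(=O)C(CC=C(C)C)(C(C)(C)C(Br)=C)C1=O | intermediate
13 | 2-(3-bromo-2-methylbut-3-en-2-yl)-2-(3-methylbut-2-en-1-yl)cyclohexane-1,3,5-trione | O=C1CC(=O)CC(=O)C1(CC=C(C)C)C(C)(C)C(Br)=C | intermediate
14 | rac-6-(3-bromo-2-methylbut-3-en-2-yl)-5-methoxy-6-(3-methylbut-2-en-1-yl)cyclohex-4-ene-1,3-dione | COC1=CC(=O)CC(=O)C1(CC=C(C)C)C(C)(C)C(Br)=C | intermediate
15 | cinchona alkaloid salt of the (6R)-enantiomer of 14 (alkaloid drawn without its configuration throughout) | CC(C)=CC[C@]1(C(C)(C)C(Br)=C)C(=O)C=C([O-])C=C1OC.COC1=CC2=C(C=CN=C2C=C1)C(C3CC4CC[NH+]3CC4C=C)O | intermediate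
16 | tert-butyl bromoacetate | CC(C)(C)OC(=O)CBr | starting material
17 | (6R)-6-(3-bromo-2-methylbut-3-en-2-yl)-5-methoxy-6-(3-methylbut-2-en-1-yl)cyclohex-4-ene-1,3-dione | CC(C)=CC[C@]1(C(C)(C)C(Br)=C)C(=O)CC(=O)C=C1OC | intermediate
18 | tert-butyl 2-[(3R)-3-(3-bromo-2-methylbut-3-en-2-yl)-4-methoxy-3-(3-methylbut-2-en-1-yl)-2,6-dioxocyclohex-4-en-1-yl]acetate | CC(C)=CC[C@]1(C(C)(C)C(Br)=C)C(=O)C(CC(=O)OC(C)(C)C)C(=O)C=C1OC | intermediate
19 | tert-butyl 2-[(1S,3R)-3-(3-bromo-2-methylbut-3-en-2-yl)-4-methoxy-1,3-bis(3-methylbut-2-en-1-yl)-2,6-dioxocyclohex-4-en-1-yl]acetate | CC(C)=CC[C@]1(C(C)(C)C(Br)=C)C(=O)[C@@](CC=C(C)C)(CC(=O)OC(C)(C)C)C(=O)C=C1OC | intermediate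
20 | trimethylsilyl 2-[(1S,3R)-3-(3-bromo-2-methylbut-3-en-2-yl)-4-methoxy-1,3-bis(3-methylbut-2-en-1-yl)-2,6-dioxocyclohex-4-en-1-yl]acetate | CC(C)=CC[C@]1(C(C)(C)C(Br)=C)C(=O)[C@@](CC=C(C)C)(CC(=O)O[Si](C)(C)C)C(=O)C=C1OC | intermediate
21 | 2-[(1S,3R)-3-(3-bromo-2-methylbut-3-en-2-yl)-4-methoxy-1,3-bis(3-methylbut-2-en-1-yl)-2,6-dioxocyclohex-4-en-1-yl]acetic acid | CC(C)=CC[C@]1(C(C)(C)C(Br)=C)C(=O)[C@@](CC=C(C)C)(CC(=O)O)C(=O)C=C1OC | intermediate
22 | N-hydroxyphthalimide | ON1C(=O)c2ccccc2C1=O | starting material
23 | 1,3-dioxoisoindolin-2-yl 2-[(1S,3R)-3-(3-bromo-2-methylbut-3-en-2-yl)-4-methoxy-1,3-bis(3-methylbut-2-en-1-yl)-2,6-dioxocyclohex-4-en-1-yl]acetate | CC(C)=CC[C@]1(C(C)(C)C(Br)=C)C(=O)[C@@](CC=C(C)C)(CC(=O)ON2C(=O)c3ccccc3C2=O)C(=O)C=C1OC | intermediate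
24 | (1R,5S)-2-methoxy-8,8-dimethyl-7-methylidene-1,5-bis(3-methylbut-2-en-1-yl)bicyclo[3.3.1]non-2-ene-4,9-dione | C=C1C[C@]2(CC=C(C)C)C(=O)[C@@](CC=C(C)C)(C(OC)=CC2=O)C1(C)C | intermediate
25 | 5-bromo-2-methylpent-2-ene | CC(C)=CCCBr | starting material
26 | lithium acetylide–ethylenediamine complex | [Li]C#C.NCCN | starting material
27 | 6-methylhept-5-en-1-yne | CC(C)=CCCC#C | intermediate
28 | [(1E)-2,6-dimethylhepta-1,5-dien-1-yl]dimethylalane | CC(C)=CCC/C(C)=C/[Al](C)C | intermediate
29 | (1E)-1-iodo-2,6-dimethylhepta-1,5-diene | CC(C)=CCC/C(C)=C/I | intermediate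
30 | (1R,5S,7S)-7-[(9-borabicyclo[3.3.1]nonan-9-yl)methyl]-2-methoxy-8,8-dimethyl-1,5-bis(3-methylbut-2-en-1-yl)bicyclo[3.3.1]non-2-ene-4,9-dione | C(B1C2CCCC1CCC2)[C@H]3C[C@]4(CC=C(C)C)C(=O)[C@@](CC=C(C)C)(C(OC)=CC4=O)C3(C)C | intermediate
31 | (1R,5S,7S)-7-[(2E)-3,7-dimethylocta-2,6-dien-1-yl]-2-methoxy-8,8-dimethyl-1,5-bis(3-methylbut-2-en-1-yl)bicyclo[3.3.1]non-2-ene-4,9-dione | CC(C)=CCC/C(C)=C/C[C@H]1C[C@]2(CC=C(C)C)C(=O)[C@@](CC=C(C)C)(C(OC)=CC2=O)C1(C)C | intermediate
32 | 3-hydroxybenzoic acid | OC(=O)c1cccc(O)c1 | starting material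
33 | tert-butyldimethylsilyl 3-[(tert-butyldimethylsilyl)oxy]benzoate | CC(C)(C)[Si](C)(C)OC(=O)c1cccc(O[Si](C)(C)C(C)(C)C)c1 | intermediate
34 | 3-[(tert-butyldimethylsilyl)oxy]benzoic acid | CC(C)(C)[Si](C)(C)Oc1cccc(C(=O)O)c1 | intermediate
35 | 3-[(tert-butyldimethylsilyl)oxy]benzoyl chloride | CC(C)(C)[Si](C)(C)Oc1cccc(C(Cl)=O)c1 | intermediate
36 | 3-lithio derivative of 31 | CC(C)=CCC/C(C)=C/C[C@H]1C[C@]2(CC=C(C)C)C(=O)[C@@](CC=C(C)C)(C(OC)=C([Li])C2=O)C1(C)C | intermediate
37 | (1R,5R,7S)-3-{3-[(tert-butyldimethylsilyl)oxy]benzoyl}-7-[(2E)-3,7-dimethylocta-2,6-dien-1-yl]-2-methoxy-8,8-dimethyl-1,5-bis(3-methylbut-2-en-1-yl)bicyclo[3.3.1]non-2-ene-4,9-dione | CC(C)=CCC/C(C)=C/C[C@H]1C[C@]2(CC=C(C)C)C(=O)[C@@](CC=C(C)C)(C(OC)=C(C(=O)c3cccc(O[Si](C)(C)C(C)(C)C)c3)C2=O)C1(C)C | intermediate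
38 | (1S,5S,7S)-7-[(2E)-3,7-dimethylocta-2,6-dien-1-yl]-4-hydroxy-3-(3-hydroxybenzoyl)-8,8-dimethyl-1,5-bis(3-methylbut-2-en-1-yl)bicyclo[3.3.1]non-3-ene-2,9-dione | CC(C)=CCC/C(C)=C/C[C@H]1C[C@]2(CC=C(C)C)C(=O)[C@@](CC=C(C)C)(C(=O)C(C(=O)c3cccc(O)c3)=C2O)C1(C)C | target

## Step count and risk

Total: 20 steps. Longest linear sequence: 16 steps (steps 1–13, 16, 19, 20).

**Step 13 (key step).** The most likely failure is that the C6 radical rearranges before nickel captures it. Dowd–Beckwith 3-exo attack on the C9 or C4 carbonyl would lead to a ring-expanded product. Reduction of the radical to a methyl group or loss of bromine from C7 are the other leaks, because capture here depends on an organonickel species formed in the same molecule. Fallback (known chemistry), from 19 back to 24: the bromoalkene is dehydrobrominated with Bu4NF·3H2O in DMF to tert-butyl 2-[(1S,3R)-4-methoxy-3-(2-methylbut-3-yn-2-yl)-1,3-bis(3-methylbut-2-en-1-yl)-2,6-dioxocyclohex-4-en-1-yl]acetate F1. The ester is cleaved as in step 11 to the corresponding acid F2, which is converted as in step 12 into its N-acyloxyphthalimide F3. Visible-light reductive decarboxylation with [Ru(bpy)3](PF6)2, Hantzsch ester and iPr2NEt then lets the C6 radical add 6-exo-dig to the alkyne, and the vinyl radical is reduced to the methylidene of 24.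

**Step 5.** The hindered dichloride may acylate slowly, and the second acylation may go to the enol oxygen and close a pyranone instead of the carbocycle. Fallback, from 8 back to 13: dichloride 10 is treated with Me2CuLi at −78 °C to give 3-(3-bromo-2-methylbut-3-en-2-yl)-3-(3-methylbut-2-en-1-yl)pentane-2,4-dione F4. Claisen condensation of one acetyl group with dimethyl carbonate (NaH, THF), followed by Dieckmann closure of the other acetyl group onto the new ester, gives 13 directly, with the carbonate carbon as C4.

**Step 7.** Methylation may go mainly to the central oxygen, or on to bis-ethers, because that oxygen is the least hindered. Fallback, from 13 back to 14: exhaustive O-methylation with excess Me3SiCHN2 gives 4-(3-bromo-2-methylbut-3-en-2-yl)-3,5-dimethoxy-4-(3-methylbut-2-en-1-yl)cyclohexa-2,5-dien-1-one F5. Nucleophilic mono-demethylation with LiI in 2,4,6-collidine, known for such dimethoxy dienones, removes one methyl group and leaves the stabilised β-diketonate of 14.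

**Step 8.** The diastereomeric salts may not crystallise, or may crystallise without enough discrimination. Fallback, from 14 to 17: racemic 14 is separated by preparative supercritical-fluid chromatography on an amylose tris(3,5-dimethylphenylcarbamate) phase, and the unwanted enantiomer is again recycled through 13. No new compound is made.

**Step 10.** O-Prenylation of the hindered enolate or poor facial selectivity at C5 would cut the yield of the cis isomer. Fallback, from 18 back to 19: O-allylation (allyl bromide, K2CO3, acetone) gives tert-butyl 2-[(5R)-2-(allyloxy)-5-(3-bromo-2-methylbut-3-en-2-yl)-4-methoxy-5-(3-methylbut-2-en-1-yl)-6-oxocyclohexa-1,3-dien-1-yl]acetate F6. Claisen rearrangement in toluene at 110 °C delivers the allyl group to C5 on the face anti to the C1 tertiary alkyl group, giving tert-butyl 2-[(1S,3R)-1-allyl-3-(3-bromo-2-methylbut-3-en-2-yl)-4-methoxy-3-(3-methylbut-2-en-1-yl)-2,6-dioxocyclohex-4-en-1-yl]acetate F7. Cross-metathesis with 2-methylbut-2-ene and the second-generation Grubbs catalyst then turns allyl into prenyl.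

**Step 16.** 9-BBN may reduce the C4 or C9 carbonyl competitively, hydroboration of the neopentyl-flanked methylidene may stall, or the β-branched alkylborane may transmetalate slowly and be lost by protodeboronation. Fallback, from 24 back to 31: catalytic hydroboration with pinacolborane and [Ir(cod)Cl]2/dppe, which has no free B–H reductant for ketones, gives the (1R,5S,7S)-7-[(4,4,5,5-tetramethyl-1,3,2-dioxaborolan-2-yl)methyl] derivative of 24 F8. KHF2 converts it into the potassium trifluoroborate F9, which is coupled with 29 using Pd(dppf)Cl2 and Cs2CO3 in THF–H2O at 80 °C.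

## Further compounds

F1 | step 13 | tert-butyl 2-[(1S,3R)-4-methoxy-3-(2-methylbut-3-yn-2-yl)-1,3-bis(3-methylbut-2-en-1-yl)-2,6-dioxocyclohex-4-en-1-yl]acetate | CC(C)=CC[C@]1(C(C)(C)C#C)C(=O)[C@@](CC=C(C)C)(CC(=O)OC(C)(C)C)C(=O)C=C1OC
F2 | step 13 | 2-[(1S,3R)-4-methoxy-3-(2-methylbut-3-yn-2-yl)-1,3-bis(3-methylbut-2-en-1-yl)-2,6-dioxocyclohex-4-en-1-yl]acetic acid | CC(C)=CC[C@]1(C(C)(C)C#C)C(=O)[C@@](CC=C(C)C)(CC(=O)O)C(=O)C=C1OC
F3 | step 13 | 1,3-dioxoisoindolin-2-yl 2-[(1S,3R)-4-methoxy-3-(2-methylbut-3-yn-2-yl)-1,3-bis(3-methylbut-2-en-1-yl)-2,6-dioxocyclohex-4-en-1-yl]acetate | CC(C)=CC[C@]1(C(C)(C)C#C)C(=O)[C@@](CC=C(C)C)(CC(=O)ON2C(=O)c3ccccc3C2=O)C(=O)C=C1OC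
F4 | step 5 | 3-(3-bromo-2-methylbut-3-en-2-yl)-3-(3-methylbut-2-en-1-yl)pentane-2,4-dione | CC(=O)C(CC=C(C)C)(C(C)=O)C(C)(C)C(Br)=C
F5 | step 7 | 4-(3-bromo-2-methylbut-3-en-2-yl)-3,5-dimethoxy-4-(3-methylbut-2-en-1-yl)cyclohexa-2,5-dien-1-one | COC1=CC(=O)C=C(OC)C1(CC=C(C)C)C(C)(C)C(Br)=C
F0 | step 8 | none | none
F6 | step 10 | tert-butyl 2-[(5R)-2-(allyloxy)-5-(3-bromo-2-methylbut-3-en-2-yl)-4-methoxy-5-(3-methylbut-2-en-1-yl)-6-oxocyclohexa-1,3-dien-1-yl]acetate | CC(C)=CC[C@]1(C(C)(C)C(Br)=C)C(=O)C(CC(=O)OC(C)(C)C)=C(OCC=C)C=C1OC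
F7 | step 10 | tert-butyl 2-[(1S,3R)-1-allyl-3-(3-bromo-2-methylbut-3-en-2-yl)-4-methoxy-3-(3-methylbut-2-en-1-yl)-2,6-dioxocyclohex-4-en-1-yl]acetate | CC(C)=CC[C@]1(C(C)(C)C(Br)=C)C(=O)[C@@](CC=C)(CC(=O)OC(C)(C)C)C(=O)C=C1OC
F8 | step 16 | (1R,5S,7S)-2-methoxy-8,8-dimethyl-1,5-bis(3-methylbut-2-en-1-yl)-7-[(4,4,5,5-tetramethyl-1,3,2-dioxaborolan-2-yl)methyl]bicyclo[3.3.1]non-2-ene-4,9-dione | C(B1OC(C)(C)C(C)(C)O1)[C@H]2C[C@]3(CC=C(C)C)C(=O)[C@@](CC=C(C)C)(C(OC)=CC3=O)C2(C)C
F9 | step 16 | potassium trifluoro{[(1R,5S,7S)-2-methoxy-8,8-dimethyl-1,5-bis(3-methylbut-2-en-1-yl)-4,9-dioxobicyclo[3.3.1]non-2-en-7-yl]methyl}borate | [K+].F[B-](F)(F)C[C@H]1C[C@]2(CC=C(C)C)C(=O)[C@@](CC=C(C)C)(C(OC)=CC2=O)C1(C)C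
A1 | alternative 1 | 4-ethoxy-7-[(2E)-3,7-dimethylocta-2,6-dien-1-yl]-8,8-dimethyl-1,5-bis(3-methylbut-2-en-1-yl)bicyclo[3.3.1]non-3-ene-2,9-dione | CC(C)=CCC/C(C)=C/C[C@H]1C[C@]2(CC=C(C)C)C(=O)[C@@](CC=C(C)C)(C(=O)C=C2OCC)C1(C)C
A2 | alternative 1 | 1-{2-[(tert-butyldimethylsilyl)oxy]-5-[(2E)-3,7-dimethylocta-2,6-dien-1-yl]-6,6-dimethyl-1,3-bis(3-methylbut-2-en-1-yl)cyclohex-2-en-1-yl}-3-ethoxyprop-2-yn-1-one | CC(C)=CCC/C(C)=C/C[C@H]1CC(CC=C(C)C)=C(O[Si](C)(C)C(C)(C)C)[C@@](CC=C(C)C)(C(=O)C#COCC)C1(C)C
A3 | alternative 2 | 1-allyl-2-methoxy-8,8-dimethyl-7-methylidenebicyclo[3.3.1]non-2-ene-4,9-dione | C=C1C[C@@H]2C(=O)[C@@](CC=C)(C(OC)=CC2=O)C1(C)C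
A4 | alternative 2 | 6-allyl-5-methoxy-6-(prop-1-en-2-yl)-2-(prop-2-yn-1-yl)cyclohex-4-ene-1,3-dione | C=CC[C@]1(C(C)=C)C(=O)C(CC#C)C(=O)C=C1OC
A5 | alternative 3 | methyl 8,8-dimethyl-2,9-dioxo-1,5-bis(3-methylbut-2-en-1-yl)bicyclo[3.3.1]nonane-7-carboxylate (ester endo) | COC(=O)[C@H]1C[C@]2(CC=C(C)C)C(=O)[C@@](CC=C(C)C)(C(=O)CC2)C1(C)C
A6 | alternative 3 | 2,2-dimethyl-6-(3-methylbut-2-en-1-yl)-6-[3-methyl-2-(3-methylbut-2-en-1-yl)but-2-enoyl]-5,6,7,8-tetrahydro-4H-1,3-benzodioxin-4-one | CC(C)=CCC(=C(C)C)C(=O)[C@]1(CC=C(C)C)CCC2=C(C1)C(=O)OC(C)(C)O2
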